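**Plan**

1. Numbering used: lactone O1, C2(=O), C3, C4(OAc), C5; exocyclic C6; chain C7–C15 (C8 OAc, C15 OBz); alkenyl group C1'=C2'. Retrosynthetic cuts, in order: the two O-acetyl bonds, C7–C8 (vinylogous Mukaiyama aldol), the lactone O1–C5 bond (cycloisomerisation), C3–C4 (Evans aldol), C4–C5 (formylation of an allenyllithium), and the C8 oxidation and benzoate on nerol.
2. Enabling feature: C5 of the oxolan-2-one ring (O1, C2–C5) is allylic, and its 2-methylprop-1-enyl group C5–C1'H=C2'(CH3)2 is the hydro-oxygenated form of a 1,1-dimethylallene. The C2 carboxyl of a γ-allenoic acid can therefore add 5-exo across C5=C1', making the ring, the C5 stereocentre and the trisubstituted alkene in one isomerisation.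
3. Forward order: nerol → benzoate → 8-oxo enal (steps 1–3); crotonate imide + allenal → syn aldol → silyl ether → acid (steps 4–8); gold-catalysed closure of the only ring (step 9); lactone silyl dienolate joined to the enal at C7–C8 (steps 10–11); desilylation and double acetylation (steps 12–13).
4. Stereochemistry: C4 from the oxazolidinone auxiliary; C5 from C4 by 1,2-induction (trans) in the ring closure; C8 from the chiral Lewis-base catalyst; the 3E alkylidene from the s-trans dienolate; the 9E alkene from the SeO2 oxidation; the 13Z alkene from nerol.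
5. Helpers: the O4 silyl group (blocks O4 as a nucleophile toward the allene, enforces trans, removed in step 12) and the C3 vinyl group with its temporary C3 stereocentre (becomes the dienolate, then C6/C7).

Key step: step 9

Assumption: the (R,R) enantiomer of the bisphosphoramide Lewis base is taken to expose the Re face of the silicon-bound aldehyde, as in its additions of silyl ketene acetals to conjugated aldehydes; if a model aldehyde shows the opposite sense, the (S,S) enantiomer is used in step 11.

**Route**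

Step 1
Reactants: 1 nerol, (2Z)-3,7-dimethylocta-2,6-dien-1-ol
Product: 2 neryl benzoate, (2Z)-3,7-dimethylocta-2,6-dien-1-yl benzoate
Conditions: BzCl, pyridine, DMAP (cat.), CH2Cl2, 0 °C to rt
Reagents that add atoms: benzoyl chloride, O=C(Cl)c1ccccc1
Why: DMAP-catalysed O-benzoylation (nucleophilic acyl substitution) of the primary allylic alcohol installs the C15 benzoate at the outset and leaves the 2Z alkene untouched; no stereocentre is formed.

Step 2
Reactants: 2 neryl benzoate
Product: 3 (2Z,6E)-8-hydroxy-3,7-dimethylocta-2,6-dien-1-yl benzoate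
Conditions: SeO2 (0.2 equiv), t-BuOOH (3 equiv), salicylic acid (0.1 equiv), CH2Cl2, rt
Reagents that add atoms: tert-butyl hydroperoxide, CC(C)(C)OO
Why: Riley-type allylic oxidation (ene reaction, then [2,3]-sigmatropic shift) should attack the electron-rich terminal alkene rather than the one deactivated by the allylic benzoate and hydroxylate its E-methyl group, which fixes the 6E geometry; any aldehyde 4 formed already is carried into step 3.

Step 3
Reactants: 3 (2Z,6E)-8-hydroxy-3,7-dimethylocta-2,6-dien-1-yl benzoate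
Product: 4 (2Z,6E)-3,7-dimethyl-8-oxoocta-2,6-dien-1-yl benzoate
Conditions: MnO2 (excess), CH2Cl2, rt
Reagents that add atoms: none
Why: Heterogeneous MnO2 oxidation is selective for the allylic alcohol and should give the E-enal without isomerising either alkene or touching the benzoate.

Step 4
Reactants: 5 (S)-4-benzyl-1,3-oxazolidin-2-one; 6 (E)-but-2-enoyl chloride
Product: 8 (4S)-4-benzyl-3-[(2E)-but-2-enoyl]-1,3-oxazolidin-2-one, via lithium oxazolidinonide 7 (not isolated)
Conditions: n-BuLi, THF, −78 °C; then 6, −78 to 0 °C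
Reagents that add atoms: none
Why: N-Acylation of the lithiated oxazolidinone with the acid chloride gives the crotonate imide that carries the auxiliary for the aldol step.

Step 5
Reactants: 9 3-methylbuta-1,2-diene; 10 N,N-dimethylformamide
Product: 13 4-methylpenta-2,3-dienal, via allenyllithium 11 (not isolated), via lithium hemiaminalate 12 (not isolated)
Conditions: n-BuLi, THF, −78 to −40 °C; 10, −78 °C; AcOH, −78 °C, then H2O; used as a cold solution
Reagents that add atoms: none
Why: Deprotonation of 1,1-dimethylallene at its only sp2 C–H gives the allenyllithium, which should be formylated at the unhindered CH terminus by DMF (Bouveault aldehyde synthesis); the allene axis is achiral because of the two methyl groups.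

Step 6
Reactants: 8 (4S)-4-benzyl-3-[(2E)-but-2-enoyl]-1,3-oxazolidin-2-one; 13 4-methylpenta-2,3-dienal
Product: 16 (4S)-4-benzyl-3-[(2S,3R)-2-ethenyl-3-hydroxy-6-methylhepta-4,5-dienoyl]-1,3-oxazolidin-2-one, via boron dienolate 14 (not isolated), via boron aldolate 15 (not isolated)
Conditions: Bu2BOTf (1.1 equiv), Et3N (1.3 equiv), CH2Cl2, −78 to 0 °C; 13, −78 to 0 °C; pH 7 buffer, MeOH, H2O2, 0 °C
Reagents that add atoms: none
Why: Evans boron aldol of the crotonate imide: the Z-configured boron dienolate reacts at its α-carbon through a chair (Zimmerman–Traxler) transition state on the face away from the benzyl group, so the syn (2S,3R) adduct should form, with the carbinol carbon (future C4) set by the auxiliary and the temporary C3 centre carrying the vinyl group.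

Step 7
Reactants: 16 (4S)-4-benzyl-3-[(2S,3R)-2-ethenyl-3-hydroxy-6-methylhepta-4,5-dienoyl]-1,3-oxazolidin-2-one
Product: 17 (4S)-4-benzyl-3-[(2S,3R)-3-[(tert-butyldimethylsilyl)oxy]-2-ethenyl-6-methylhepta-4,5-dienoyl]-1,3-oxazolidin-2-one
Conditions: TBSOTf, 2,6-lutidine, CH2Cl2, −78 to 0 °C
Reagents that add atoms: tert-butyldimethylsilyl triflate, CC(C)(C)[Si](C)(C)OS(=O)(=O)C(F)(F)F
Why: Silylation of the secondary allenyl carbinol; the bulky silyl group later removes O4 as a nucleophile toward the allene and biases the ring closure toward trans.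

Step 8
Reactants: 17 (4S)-4-benzyl-3-[(2S,3R)-3-[(tert-butyldimethylsilyl)oxy]-2-ethenyl-6-methylhepta-4,5-dienoyl]-1,3-oxazolidin-2-one
Product: 19 (2S,3R)-3-[(tert-butyldimethylsilyl)oxy]-2-ethenyl-6-methylhepta-4,5-dienoic acid, via peroxy acid 18 (not isolated)
Conditions: LiOH, H2O2, THF/H2O (3:1), 0 °C; aq. Na2SO3; HCl to pH 3
Reagents that add atoms: hydrogen peroxide (as LiOOH), OO
Why: Lithium hydroperoxide should cleave the exocyclic imide carbonyl selectively (hydroperoxide attack, then sulfite reduction of the peracid), which frees the carboxylic acid needed as internal nucleophile and returns the auxiliary without epimerising C3 or touching the allene.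

Step 9
Reactants: 19 (2S,3R)-3-[(tert-butyldimethylsilyl)oxy]-2-ethenyl-6-methylhepta-4,5-dienoic acid
Product: 21 (3S,4S,5R)-4-[(tert-butyldimethylsilyl)oxy]-3-ethenyl-5-(2-methylprop-1-en-1-yl)oxolan-2-one, via alkenylgold lactone 20 (not isolated)
Conditions: (t-Bu)2(2-biphenylyl)PAuCl (5 mol %), AgOTs (5 mol %), toluene, 23 °C
Reagents that add atoms: none
Why: The cationic monovalent gold complex formed from the chloride and AgOTs binds the C5=C1' π bond of the 1,1-dimethylallene, the carboxyl oxygen adds to C5 anti to gold to give the alkenylgold 20, and protodeauration at C1' releases the catalyst and leaves the 2-methylprop-1-enyl group. The closest known reaction type is the gold-catalysed hydroacyloxylation (cycloisomerisation) of γ-allenoic acids to γ-alkenyl-γ-butyrolactones, the acid analogue of allenol hydroalkoxylation. The oxolan-2-one ring closes 5-exo-trig on the proximal allene double bond, which is preferred over attack at the central or the dimethyl-substituted carbon (six- or seven-membered rings). The new stereocentre C5 is controlled by the adjacent silyloxy-bearing C4: in the envelope-like transition state the bulky OTBS group and the C3 vinyl group trans to it stay pseudo-equatorial and turn away from the ligated gold, so the alkenyl group should end up trans to OTBS, and because C–O formation is reversible before protodeauration the more stable all-trans alkenylgold is the one drained. The step needs 4,5-trans over 4,5-cis selectivity and chemoselectivity for the carboxyl oxygen over O4 and the C3 vinyl group; the silyl cap removes the 5-endo attack of O4 on the allene, and the intramolecular oxygen nucleophile should outrun ene-allene carbocyclisation.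

Step 10
Reactants: 21 (3S,4S,5R)-4-[(tert-butyldimethylsilyl)oxy]-3-ethenyl-5-(2-methylprop-1-en-1-yl)oxolan-2-one
Product: 22 tert-butyl{[(4S,5R)-4-[(tert-butyldimethylsilyl)oxy]-3-ethenyl-5-(2-methylprop-1-en-1-yl)-4,5-dihydrofuran-2-yl]oxy}dimethylsilane
Conditions: TBSOTf, Et3N, CH2Cl2, 0 °C; salts removed with pentane, used crude
Reagents that add atoms: tert-butyldimethylsilyl triflate, CC(C)(C)[Si](C)(C)OS(=O)(=O)C(F)(F)F
Why: Soft enolisation (O-silylation of the lactone carbonyl, then removal of the doubly activated C3–H by Et3N) should give the silyl ketene acetal, that is the 2-silyloxy-3-vinyl-4,5-dihydrofuran dienolate; the temporary C3 stereocentre is deliberately erased and no free enolate that could expel the C4 silyloxide is formed.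

Step 11
Reactants: 22 tert-butyl{[(4S,5R)-4-[(tert-butyldimethylsilyl)oxy]-3-ethenyl-5-(2-methylprop-1-en-1-yl)-4,5-dihydrofuran-2-yl]oxy}dimethylsilane; 4 (2Z,6E)-3,7-dimethyl-8-oxoocta-2,6-dien-1-yl benzoate
Product: 24 (2Z,6E,8R)-10-[(3E,4S,5R)-4-[(tert-butyldimethylsilyl)oxy]-5-(2-methylprop-1-en-1-yl)-2-oxooxolan-3-ylidene]-8-hydroxy-3,7-dimethyldeca-2,6-dien-1-yl benzoate, via trichlorosilyl ether 23 (not isolated)
Conditions: SiCl4 (1.1 equiv), (R,R)-bisphosphoramide Lewis base [pentamethylene-linked bis(N,N'-dimethyl-1,1'-binaphthyl-2,2'-diamine phosphoramide), 5 mol %], i-Pr2NEt (10 mol %), CH2Cl2, −78 °C; sat. aq. NaHCO3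
Reagents that add atoms: none
Why: Vinylogous Mukaiyama aldol under Lewis-base activation of SiCl4: the chiral phosphoramide-bound trichlorosilyl cation binds aldehyde 4 and exposes its Re face to the terminal CH2 (C7) of the dienolate, whose α-carbon C3 is fully substituted so that only γ-attack is open, which should set 8R by catalyst control (the lactone stereocentres are remote) and, through the s-trans diene conformer that keeps C7 away from the C2 silyloxy group, the 3E alkylidene.

Step 12
Reactants: 24 (2Z,6E,8R)-10-[(3E,4S,5R)-4-[(tert-butyldimethylsilyl)oxy]-5-(2-methylprop-1-en-1-yl)-2-oxooxolan-3-ylidene]-8-hydroxy-3,7-dimethyldeca-2,6-dien-1-yl benzoate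
Product: 25 (2Z,6E,8R)-8-hydroxy-10-[(3E,4S,5R)-4-hydroxy-5-(2-methylprop-1-en-1-yl)-2-oxooxolan-3-ylidene]-3,7-dimethyldeca-2,6-dien-1-yl benzoate
Conditions: HF·pyridine, pyridine, THF, 0 °C to rt
Reagents that add atoms: none
Why: Fluoride-induced cleavage of the secondary silyl ether under buffered conditions should spare the lactone, the benzoate and the allylic C5–O and C8–O bonds; no stereocentre is touched.

Step 13
Reactants: 25 (2Z,6E,8R)-8-hydroxy-10-[(3E,4S,5R)-4-hydroxy-5-(2-methylprop-1-en-1-yl)-2-oxooxolan-3-ylidene]-3,7-dimethyldeca-2,6-dien-1-yl benzoate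
Product: 26 (2Z,6E,8R)-8-acetoxy-10-[(3E,4S,5R)-4-acetoxy-5-(2-methylprop-1-en-1-yl)-2-oxooxolan-3-ylidene]-3,7-dimethyldeca-2,6-dien-1-yl benzoate (target)
Conditions: Ac2O, pyridine, DMAP (cat.), CH2Cl2, 0 °C to rt
Reagents that add atoms: acetic anhydride, CC(=O)OC(C)=O
Why: DMAP-catalysed acetylation of both secondary allylic hydroxyls (O4 and O8) completes the target without affecting any stereocentre.

**Compound list**

1 | nerol, (2Z)-3,7-dimethylocta-2,6-dien-1-ol | CC(C)=CCC/C(C)=C\CO | starting material
2 | neryl benzoate, (2Z)-3,7-dimethylocta-2,6-dien-1-yl benzoate | CC(C)=CCC/C(C)=C\COC(=O)c1ccccc1 | intermediate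
3 | (2Z,6E)-8-hydroxy-3,7-dimethylocta-2,6-dien-1-yl benzoate | OC/C(C)=C/CC/C(C)=C\COC(=O)c1ccccc1 | intermediate
4 | (2Z,6E)-3,7-dimethyl-8-oxoocta-2,6-dien-1-yl benzoate | O=C/C(C)=C/CC/C(C)=C\COC(=O)c1ccccc1 | intermediate
5 | (S)-4-benzyl-1,3-oxazolidin-2-one | O=C1N[C@@H](Cc2ccccc2)CO1 | starting material
6 | (E)-but-2-enoyl chloride | C/C=C/C(Cl)=O | starting material
7 | lithium salt of 5 (N-lithio oxazolidinone) | [Li]N1[C@@H](Cc2ccccc2)COC1=O | intermediate
8 | (4S)-4-benzyl-3-[(2E)-but-2-enoyl]-1,3-oxazolidin-2-one | C/C=C/C(=O)N1[C@@H](Cc2ccccc2)COC1=O | intermediate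
9 | 3-methylbuta-1,2-diene | CC(C)=C=C | starting material
10 | N,N-dimethylformamide | CN(C)C=O | starting material
11 | (3-methylbuta-1,2-dien-1-yl)lithium | [Li]C=C=C(C)C | intermediate
12 | lithium 1-(dimethylamino)-4-methylpenta-2,3-dien-1-olate | [Li]OC(N(C)C)C=C=C(C)C | intermediate
13 | 4-methylpenta-2,3-dienal | CC(C)=C=CC=O | intermediate
14 | dibutylboron Z-dienolate of 8, (4S)-4-benzyl-3-[(1Z)-1-(dibutylboranyloxy)buta-1,3-dien-1-yl]-1,3-oxazolidin-2-one | C=C/C=C(\OB(CCCC)CCCC)N1[C@@H](Cc2ccccc2)COC1=O | intermediate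
15 | dibutylboron aldolate of 16 (O–BBu2 on the carbinol oxygen) | C=C[C@H](C(=O)N1[C@@H](Cc2ccccc2)COC1=O)[C@H](OB(CCCC)CCCC)C=C=C(C)C | intermediate
16 | (4S)-4-benzyl-3-[(2S,3R)-2-ethenyl-3-hydroxy-6-methylhepta-4,5-dienoyl]-1,3-oxazolidin-2-one | C=C[C@H](C(=O)N1[C@@H](Cc2ccccc2)COC1=O)[C@H](O)C=C=C(C)C | intermediate
17 | (4S)-4-benzyl-3-[(2S,3R)-3-[(tert-butyldimethylsilyl)oxy]-2-ethenyl-6-methylhepta-4,5-dienoyl]-1,3-oxazolidin-2-one | C=C[C@H](C(=O)N1[C@@H](Cc2ccccc2)COC1=O)[C@H](O[Si](C)(C)C(C)(C)C)C=C=C(C)C | intermediate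
18 | (2S,3R)-3-[(tert-butyldimethylsilyl)oxy]-2-ethenyl-6-methylhepta-4,5-dieneperoxoic acid | C=C[C@H](C(=O)OO)[C@H](O[Si](C)(C)C(C)(C)C)C=C=C(C)C | intermediate
19 | (2S,3R)-3-[(tert-butyldimethylsilyl)oxy]-2-ethenyl-6-methylhepta-4,5-dienoic acid | C=C[C@H](C(=O)O)[C@H](O[Si](C)(C)C(C)(C)C)C=C=C(C)C | intermediate
20 | alkenylgold lactone: 21 with the (t-Bu)2(2-biphenylyl)PAu fragment in place of H on C1' | CC(C)=C([Au-][P+](C(C)(C)C)(C(C)(C)C)c1ccccc1-c1ccccc1)[C@H]1OC(=O)[C@@H](C=C)[C@@H]1O[Si](C)(C)C(C)(C)C | intermediate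
21 | (3S,4S,5R)-4-[(tert-butyldimethylsilyl)oxy]-3-ethenyl-5-(2-methylprop-1-en-1-yl)oxolan-2-one | C=C[C@@H]1C(=O)O[C@H](C=C(C)C)[C@H]1O[Si](C)(C)C(C)(C)C | intermediate
22 | tert-butyl{[(4S,5R)-4-[(tert-butyldimethylsilyl)oxy]-3-ethenyl-5-(2-methylprop-1-en-1-yl)-4,5-dihydrofuran-2-yl]oxy}dimethylsilane | C=CC1=C(O[Si](C)(C)C(C)(C)C)O[C@H](C=C(C)C)[C@H]1O[Si](C)(C)C(C)(C)C | intermediate
23 | trichlorosilyl ether of 24 (O8–SiCl3) | Cl[Si](Cl)(Cl)O[C@H](C/C=C1/C(=O)O[C@H](C=C(C)C)[C@H]1O[Si](C)(C)C(C)(C)C)/C(C)=C/CC/C(C)=C\COC(=O)c1ccccc1 | intermediate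
24 | (2Z,6E,8R)-10-[(3E,4S,5R)-4-[(tert-butyldimethylsilyl)oxy]-5-(2-methylprop-1-en-1-yl)-2-oxooxolan-3-ylidene]-8-hydroxy-3,7-dimethyldeca-2,6-dien-1-yl benzoate | O[C@H](C/C=C1/C(=O)O[C@H](C=C(C)C)[C@H]1O[Si](C)(C)C(C)(C)C)/C(C)=C/CC/C(C)=C\COC(=O)c1ccccc1 | intermediate
25 | (2Z,6E,8R)-8-hydroxy-10-[(3E,4S,5R)-4-hydroxy-5-(2-methylprop-1-en-1-yl)-2-oxooxolan-3-ylidene]-3,7-dimethyldeca-2,6-dien-1-yl benzoate | O[C@H](C/C=C1/C(=O)O[C@H](C=C(C)C)[C@H]1O)/C(C)=C/CC/C(C)=C\COC(=O)c1ccccc1 | intermediate
26 | (2Z,6E,8R)-8-acetoxy-10-[(3E,4S,5R)-4-acetoxy-5-(2-methylprop-1-en-1-yl)-2-oxooxolan-3-ylidene]-3,7-dimethyldeca-2,6-dien-1-yl benzoate | CC(=O)O[C@H](C/C=C1/C(=O)O[C@H](C=C(C)C)[C@H]1OC(C)=O)/C(C)=C/CC/C(C)=C\COC(=O)c1ccccc1 | target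

**Step count and risks**

Total step count: 13. Longest linear sequence: 9 steps (from 5 through steps 4 and 6–13; the branch from 9 through steps 5–13 is equally long; the nerol branch joins after 3 steps).

Steps most likely to fail:

1. Step 11. What may go wrong: loss of facial control at the aldehyde carbonyl, because the bulky ring-bound dienolate lies outside the usual nucleophiles of the chiral Lewis base, so that both C8 epimers form. Fallback (the stereocentre is set by reduction instead of by C–C bond formation): the fallback sets out from 22 and 4. BF3·OEt2 in CH2Cl2 at −78 °C should give the vinylogous aldol adduct as the C8-epimeric alcohols, (2Z,6E,8RS)-10-[(3E,4S,5R)-4-[(tert-butyldimethylsilyl)oxy]-5-(2-methylprop-1-en-1-yl)-2-oxooxolan-3-ylidene]-8-hydroxy-3,7-dimethyldeca-2,6-dien-1-yl benzoate F1. Oxidation with DMP (the triacetoxy periodinane, NaHCO3-buffered, CH2Cl2) should give the enone (2Z,6E)-10-[(3E,4S,5R)-4-[(tert-butyldimethylsilyl)oxy]-5-(2-methylprop-1-en-1-yl)-2-oxooxolan-3-ylidene]-3,7-dimethyl-8-oxodeca-2,6-dien-1-yl benzoate F2. Corey–Bakshi–Shibata reduction with (S)-2-methyl-CBS-oxazaborolidine and catecholborane in toluene at −78 °C, with the α-methyl alkenyl group as the large substituent, should give the 8R alcohol, and the route is rejoined at 24.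

2. Step 9. What may go wrong: insufficient face discrimination at the allene terminus under kinetic control, so that the 4,5-cis lactone forms beside 21. Fallback (thermodynamic stereoconvergence instead of kinetic induction): the fallback sets out from 19. The gold-catalysed closure is run as before and the cis epimer in the mixture, (3S,4S,5S)-4-[(tert-butyldimethylsilyl)oxy]-3-ethenyl-5-(2-methylprop-1-en-1-yl)oxolan-2-one F3, is not separated. Pd(PPh3)4 (zerovalent palladium, 5 mol %) in THF at rt should reversibly ionise the allylic C5–O bond of both epimers, and re-closure should funnel the mixture to the more stable all-trans lactone, so the route is rejoined at 21.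

3. Step 5. What may go wrong: base-promoted isomerisation of the volatile allenal to the conjugated 2,4-dienal and its oligomerisation while the hemiaminal is hydrolysed in the presence of dimethylamine and lithium salts. Fallback (C4 is introduced at the alcohol level and oxidised under neutral conditions): the fallback sets out from 9. Lithiation as before and trapping of 11 with paraformaldehyde should give lithium 4-methylpenta-2,3-dien-1-olate F4 and, after an acetic acid quench, the stable and distillable 4-methylpenta-2,3-dien-1-ol F5. MnO2 in CH2Cl2 then generates the aldehyde as a neutral solution that is filtered and used at once in step 6, so the route is rejoined at 13.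

**Further compounds**

F1 | step 11 | (2Z,6E,8RS)-10-[(3E,4S,5R)-4-[(tert-butyldimethylsilyl)oxy]-5-(2-methylprop-1-en-1-yl)-2-oxooxolan-3-ylidene]-8-hydroxy-3,7-dimethyldeca-2,6-dien-1-yl benzoate (C8 epimer mixture) | OC(C/C=C1/C(=O)O[C@H](C=C(C)C)[C@H]1O[Si](C)(C)C(C)(C)C)/C(C)=C/CC/C(C)=C\COC(=O)c1ccccc1
F2 | step 11 | (2Z,6E)-10-[(3E,4S,5R)-4-[(tert-butyldimethylsilyl)oxy]-5-(2-methylprop-1-en-1-yl)-2-oxooxolan-3-ylidene]-3,7-dimethyl-8-oxodeca-2,6-dien-1-yl benzoate | O=C(C/C=C1/C(=O)O[C@H](C=C(C)C)[C@H]1O[Si](C)(C)C(C)(C)C)/C(C)=C/CC/C(C)=C\COC(=O)c1ccccc1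
F3 | step 9 | (3S,4S,5S)-4-[(tert-butyldimethylsilyl)oxy]-3-ethenyl-5-(2-methylprop-1-en-1-yl)oxolan-2-one | C=C[C@@H]1C(=O)O[C@@H](C=C(C)C)[C@H]1O[Si](C)(C)C(C)(C)C
F4 | step 5 | lithium 4-methylpenta-2,3-dien-1-olate | [Li]OCC=C=C(C)C
F5 | step 5 | 4-methylpenta-2,3-dien-1-ol | OCC=C=C(C)C
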